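**Retrosynthetic overview**
Numbering: ring A = C1–C6 (C3–OAc, C4(Me)=C5), ring B = C1, C6, C7–C10 (C7=C11 exocyclic, C9–OAc, C10–Me), C12 = CH2O carbon on C11; C1/C6 are the ring-fusion carbons.
Target 24 ⇐ diol 23 (bis-acetylation); ring B is closed last through C9–C10, by adding a C10 organochromium (from cobalt-hydride H-atom transfer to a C1 vinyl group) to the C9 aldehyde of 20.
Enabling feature: the tetrasubstituted exocyclic C7=C11 alkene of ring B next to ring-fusion carbon C6; allylic 1,3-strain between the C11 methyl and C6 holds C6–H in the alkene plane, so ring B closes through one chair and C9, C10 and the C10 methyl (from the vinyl CH2) come out all-equatorial.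
Side chain ⇐ (Z)-enol triflate of β-keto ester 13 + Negishi coupling (fixes the alkene geometry); 13 ⇐ cis vinyl acid 9 ⇐ zinc fragmentation of an iodomethyl lactone.
Ring A is formed first, by a Diels–Alder reaction of a 1-methoxy-3-silyloxy diene with (R)-5-(hydroxymethyl)butenolide (sets C1 and C6; the butenolide stereocentre is then erased as the vinyl carbon C10); ring B is formed second.

Key step: step 13

Assumption: 1 and 3 are taken as purchasable, and the free hydroxyl of 3 is taken to survive the thermal cycloaddition (excess diene).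

Step 1
Reactants: 1 (E)-4-methoxy-3-methylbut-3-en-2-one
Product: 2 (E)-1-methoxy-2-methyl-3-(trimethylsilyloxy)buta-1,3-diene
Conditions: TMSCl, Et3N, ZnCl2 (cat.), benzene, 40 °C
Reagents that add atoms: chlorotrimethylsilane, C[Si](C)(C)Cl
Why: Silyl enol ether formation at the acetyl methyl (soft enolisation) should give the cross-conjugated 2-silyloxy diene with the enol ether geometry unchanged.

Step 2
Reactants: 2 (E)-1-methoxy-2-methyl-3-(trimethylsilyloxy)buta-1,3-diene; 3 (R)-5-(hydroxymethyl)furan-2(5H)-one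
Product: 5 cis-fused 3-(hydroxymethyl)-6-methyl-3a,4-dihydroisobenzofuran-1,5(3H,7aH)-dione, via silyl enol ether cycloadduct 4 (not isolated)
Conditions: toluene, 110 °C, sealed tube; then 0.1 M HCl, THF, 0 °C
Reagents that add atoms: none
Why: Diels–Alder reaction in which the diene CH2 terminus bonds to the butenolide β-carbon (C1), the cis dienophile gives the cis ring fusion and the diene adds anti to the hydroxymethyl group (sets C1 and C6), after which acid hydrolysis and β-elimination of methanol should give the enone.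

Step 3
Reactants: 5 cis-fused 3-(hydroxymethyl)-6-methyl-3a,4-dihydroisobenzofuran-1,5(3H,7aH)-dione
Product: 6 cis-fused 3-(iodomethyl)-6-methyl-3a,4-dihydroisobenzofuran-1,5(3H,7aH)-dione
Conditions: I2, PPh3, imidazole, CH2Cl2, 0 to 23 °C
Reagents that add atoms: iodine, II
Why: Appel reaction on the only (primary) alcohol; the enone and lactone are inert and the cis ring fusion is held by the lactone.

Step 4
Reactants: 6 cis-fused 3-(iodomethyl)-6-methyl-3a,4-dihydroisobenzofuran-1,5(3H,7aH)-dione
Product: 7 5-hydroxy-3-(iodomethyl)-6-methyl-3a,4,5,7a-tetrahydroisobenzofuran-1(3H)-one (5-OH on the lactone face)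
Conditions: NaBH4, CeCl3·7H2O, MeOH, −78 °C
Reagents that add atoms: none
Why: Luche reduction (1,2-selective) in which hydride should attack the convex face, anti to the cis-fused lactone, so that the new C3 hydroxyl is cis to the lactone carbons (sets C3).

Step 5
Reactants: 7 5-hydroxy-3-(iodomethyl)-6-methyl-3a,4,5,7a-tetrahydroisobenzofuran-1(3H)-one
Product: 8 5-O-triethylsilyl ether of 7
Conditions: Et3SiOTf, 2,6-lutidine, CH2Cl2, −78 °C
Reagents that add atoms: triethylsilyl trifluoromethanesulfonate, CC[Si](CC)(CC)OS(=O)(=O)C(F)(F)F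
Why: Silylation of the secondary allylic alcohol with a silyl triflate and a hindered, non-nucleophilic base that does not alkylate at the primary iodide.

Step 6
Reactants: 8 5-O-triethylsilyl ether of 7
Product: 9 all-cis-3-methyl-4-(triethylsilyloxy)-6-vinylcyclohex-2-ene-1-carboxylic acid
Conditions: Zn dust (activated), THF/AcOH (10:1), 23 °C
Reagents that add atoms: none
Why: Reductive β-elimination of a β-acyloxy alkyl iodide (zinc insertion then fragmentation, the reverse of an iodolactonisation) should open the lactone to the acid and turn the former carbinol carbon into the vinyl CH (C10) without touching C1 or C6.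

Step 7
Reactants: 9 all-cis-3-methyl-4-(triethylsilyloxy)-6-vinylcyclohex-2-ene-1-carboxylic acid; 10 ethyl hydrogen methylmalonate
Product: 13 ethyl 2-methyl-3-oxo-3-[all-cis-3-methyl-4-(triethylsilyloxy)-6-vinylcyclohex-2-en-1-yl]propanoate (C2 epimers), via N-acylimidazole 11 (not isolated), via acylmalonic half-ester 12 (not isolated)
Conditions: CDI, THF, 23 °C; then 10 pre-treated with i-PrMgCl (2 equiv), THF, 0 to 40 °C; aq. citric acid
Reagents that add atoms: none
Why: Acyl imidazolide formation and C-acylation of a magnesium malonate half-ester enolate with decarboxylation (decarboxylative Claisen condensation), near-neutral conditions that should not epimerise C6.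

Step 8
Reactants: 13 ethyl 2-methyl-3-oxo-3-[all-cis-3-methyl-4-(triethylsilyloxy)-6-vinylcyclohex-2-en-1-yl]propanoate
Product: 15 ethyl (Z)-2-methyl-3-[ring A unit]-3-(trifluoromethylsulfonyloxy)prop-2-enoate, via sodium enolate 14 (not isolated)
Conditions: NaH, Et2O, 0 °C; then Tf2O, −78 to 0 °C
Reagents that add atoms: trifluoromethanesulfonic anhydride, O=S(=O)(OS(=O)(=O)C(F)(F)F)C(F)(F)F
Why: O-triflation of the sodium-chelated β-keto ester enolate should give the (Z)-enol triflate (OTf cis to CO2Et), which fixes the later C8/C12 cis relationship.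

Step 9
Reactants: 15 ethyl (Z)-2-methyl-3-[ring A unit]-3-(trifluoromethylsulfonyloxy)prop-2-enoate; 16 (1,3-dioxolan-2-ylmethyl)zinc bromide
Product: 17 ethyl (E)-4-(1,3-dioxolan-2-yl)-2-methyl-3-[all-cis-3-methyl-4-(triethylsilyloxy)-6-vinylcyclohex-2-en-1-yl]but-2-enoate
Conditions: Pd(PPh3)4 (5 mol%), THF, 50 °C
Reagents that add atoms: none
Why: Negishi cross-coupling of an activated alkenyl triflate with an alkylzinc reagent, stereoretentive at the alkene, so the C8 methylene ends cis to the ester carbon (C12).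

Step 10
Reactants: 17 ethyl (E)-4-(1,3-dioxolan-2-yl)-2-methyl-3-[ring A unit]but-2-enoate
Product: 18 (E)-4-(1,3-dioxolan-2-yl)-2-methyl-3-[all-cis-3-methyl-4-(triethylsilyloxy)-6-vinylcyclohex-2-en-1-yl]but-2-en-1-ol
Conditions: i-Bu2AlH (3 equiv), CH2Cl2, −78 to −20 °C; aq. potassium sodium tartrate
Reagents that add atoms: none
Why: 1,2-Reduction of the enoate by an aluminium hydride to the allylic alcohol; acetal, silyl ether and alkenes are inert.

Step 11
Reactants: 18 (E)-4-(1,3-dioxolan-2-yl)-2-methyl-3-[ring A unit]but-2-en-1-ol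
Product: 19 formate ester of 18
Conditions: 2,2,2-trifluoroethyl formate (neat), 60 °C
Reagents that add atoms: 2,2,2-trifluoroethyl formate, O=COCC(F)(F)F
Why: O-Formylation by transesterification with an activated formate on the only free alcohol, under neutral conditions that keep the silyl ether and acetal.

Step 12
Reactants: 19 formate ester of 18
Product: 20 (E)-3-[all-cis-4-hydroxy-3-methyl-6-vinylcyclohex-2-en-1-yl]-2-methyl-5-oxopent-2-en-1-yl formate
Conditions: PPTS (0.2 equiv), acetone/H2O (5:1), 40 °C
Reagents that add atoms: water, O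
Why: Acid-catalysed acetal hydrolysis with concurrent cleavage of the triethylsilyl ether, kept mild so that the β,γ-unsaturated aldehyde stays unconjugated and the formate survives.

Step 13
Reactants: 20 (E)-3-[all-cis-4-hydroxy-3-methyl-6-vinylcyclohex-2-en-1-yl]-2-methyl-5-oxopent-2-en-1-yl formate
Product: 23 (1R,3S,6R,9S,10S)-3,9-dihydroxy bicyclic 12-formate (ring B closed), via C10 secondary radical 21 (not isolated), via C10 alkylchromium species 22 (not isolated)
Conditions: CrCl2 (4 equiv), cobalt phthalocyanine CoC32H16N8 (10 mol%), 2,4,6-collidinium chloride (1.5 equiv), DMF, 23 °C; aq. NH4Cl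
Reagents that add atoms: none
Why: Proposed new method: a cobalt hydride, formed from monovalent cobalt (CrCl2 reduction of the catalyst) and collidinium, should transfer H• to the terminal CH2 of the vinyl group (Markovnikov), and the secondary C10 radical 21 is captured by the excess divalent chromium to give alkylchromium 22, which adds to the C9 aldehyde as in a Nozaki–Hiyama–Kishi reaction. The closest known reaction types are the cobalt-catalysed generation of alkylchromium reagents from alkyl halides with their aldehyde-selective addition, and the metal-hydride H-atom-transfer, branch-selective coupling of unactivated terminal olefins with aldehydes. Ring B closes in the 6-exo-trig mode onto the C9 carbonyl carbon through a chair transition state. Allylic 1,3-strain between the C11 methyl and C6 keeps C6–H in the alkene plane and the C6–C5 bond axial, so the configurationally labile C10–Cr centre should place its methyl equatorial (10-Me cis to H1) and the aldehyde oxygen equatorial (9-OH trans to that methyl); both new stereocentres are thus controlled by C1/C6 and the alkene. The step needs H-atom transfer to the monosubstituted vinyl group rather than the tri- and tetrasubstituted alkenes (steric preference of the cobalt hydride), radical capture by chromium faster than radical addition to C=O (large excess of CrCl2; this avoids an alkoxyl radical that would fragment to the C8 allylic radical), and aldehyde over formate selectivity (inherent to organochromium reagents).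

Step 14
Reactants: 23 (1R,3S,6R,9S,10S)-3,9-dihydroxy bicyclic 12-formate
Product: 24 target, (1R,3S,6R,9S,10S)-3,9-diacetoxy bicyclic 12-formate with (E)-C7=C11
Conditions: Ac2O, pyridine, DMAP (cat.), CH2Cl2, 0 to 23 °C
Reagents that add atoms: acetic anhydride, CC(=O)OC(C)=O
Why: DMAP-catalysed acylation of both secondary alcohols; the formate is not exchanged under these conditions.

**Compound list**
1 | (E)-4-methoxy-3-methylbut-3-en-2-one | CO/C=C(\C)C(C)=O | starting material
2 | (E)-1-methoxy-2-methyl-3-(trimethylsilyloxy)buta-1,3-diene | CO/C=C(\C)C(=C)O[Si](C)(C)C | intermediate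
3 | (R)-5-(hydroxymethyl)furan-2(5H)-one | OC[C@@H]1OC(=O)C=C1 | starting material
4 | endo cycloadduct, cis-fused 3-(hydroxymethyl)-7-methoxy-6-methyl-5-(trimethylsilyloxy)-3a,4,7,7a-tetrahydroisobenzofuran-1(3H)-one (H-3a/H-7a cis, CH2OH on their face, OMe on the other face) | CO[C@H]1C(C)=C(O[Si](C)(C)C)C[C@@H]2[C@H]1C(=O)O[C@H]2CO | intermediate
5 | cis-fused 3-(hydroxymethyl)-6-methyl-3a,4-dihydroisobenzofuran-1,5(3H,7aH)-dione (CH2OH cis to H-3a/H-7a) | O=C1C[C@H]2[C@H](CO)OC(=O)[C@H]2C=C1C | intermediate
6 | cis-fused 3-(iodomethyl)-6-methyl-3a,4-dihydroisobenzofuran-1,5(3H,7aH)-dione | O=C1C[C@H]2[C@H](CI)OC(=O)[C@H]2C=C1C | intermediate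
7 | 5-hydroxy-3-(iodomethyl)-6-methyl-3a,4,5,7a-tetrahydroisobenzofuran-1(3H)-one (5-OH trans to H-3a/H-7a) | O[C@H]1C[C@H]2[C@H](CI)OC(=O)[C@H]2C=C1C | intermediate
8 | 5-O-triethylsilyl ether of 7 | CC[Si](CC)(CC)O[C@H]1C[C@H]2[C@H](CI)OC(=O)[C@H]2C=C1C | intermediate
9 | all-cis-3-methyl-4-(triethylsilyloxy)-6-vinylcyclohex-2-ene-1-carboxylic acid | CC[Si](CC)(CC)O[C@H]1C[C@@H](C=C)[C@@H](C(=O)O)C=C1C | intermediate
10 | ethyl hydrogen methylmalonate | CCOC(=O)C(C)C(=O)O | starting material
11 | N-acylimidazole of 9 | CC[Si](CC)(CC)O[C@H]1C[C@@H](C=C)[C@@H](C(=O)n2ccnc2)C=C1C | intermediate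
12 | 2-acyl-2-methylmalonic acid monoethyl ester (acyl = that of 9) | CC[Si](CC)(CC)O[C@H]1C[C@@H](C=C)[C@@H](C(=O)C(C)(C(=O)O)C(=O)OCC)C=C1C | intermediate
13 | ethyl 2-methyl-3-oxo-3-[all-cis-3-methyl-4-(triethylsilyloxy)-6-vinylcyclohex-2-en-1-yl]propanoate (C2 epimers) | CC[Si](CC)(CC)O[C@H]1C[C@@H](C=C)[C@@H](C(=O)C(C)C(=O)OCC)C=C1C | intermediate
14 | sodium (Z)-enolate of 13 | CC[Si](CC)(CC)O[C@H]1C[C@@H](C=C)[C@@H](/C([O-])=C(\C)C(=O)OCC)C=C1C.[Na+] | intermediate
15 | ethyl (Z)-2-methyl-3-[all-cis-3-methyl-4-(triethylsilyloxy)-6-vinylcyclohex-2-en-1-yl]-3-(trifluoromethylsulfonyloxy)prop-2-enoate | CC[Si](CC)(CC)O[C@H]1C[C@@H](C=C)[C@@H](/C(OS(=O)(=O)C(F)(F)F)=C(\C)C(=O)OCC)C=C1C | intermediate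
16 | (1,3-dioxolan-2-ylmethyl)zinc bromide | Br[Zn]CC1OCCO1 | starting material
17 | ethyl (E)-4-(1,3-dioxolan-2-yl)-2-methyl-3-[all-cis-3-methyl-4-(triethylsilyloxy)-6-vinylcyclohex-2-en-1-yl]but-2-enoate | CC[Si](CC)(CC)O[C@H]1C[C@@H](C=C)[C@@H](/C(CC2OCCO2)=C(\C)C(=O)OCC)C=C1C | intermediate
18 | (E)-4-(1,3-dioxolan-2-yl)-2-methyl-3-[all-cis-3-methyl-4-(triethylsilyloxy)-6-vinylcyclohex-2-en-1-yl]but-2-en-1-ol | CC[Si](CC)(CC)O[C@H]1C[C@@H](C=C)[C@@H](/C(CC2OCCO2)=C(\C)CO)C=C1C | intermediate
19 | formate ester of 18 | CC[Si](CC)(CC)O[C@H]1C[C@@H](C=C)[C@@H](/C(CC2OCCO2)=C(\C)COC=O)C=C1C | intermediate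
20 | (E)-3-[all-cis-4-hydroxy-3-methyl-6-vinylcyclohex-2-en-1-yl]-2-methyl-5-oxopent-2-en-1-yl formate | O[C@H]1C[C@@H](C=C)[C@@H](/C(CC=O)=C(\C)COC=O)C=C1C | intermediate
21 | C10 secondary radical from 20 | O[C@H]1C[C@@H]([CH]C)[C@@H](/C(CC=O)=C(\C)COC=O)C=C1C | intermediate
22 | C10 alkylchromium dichloride species | O[C@H]1C[C@@H](C(C)[Cr](Cl)Cl)[C@@H](/C(CC=O)=C(\C)COC=O)C=C1C | intermediate
23 | (1R,3S,6R,9S,10S)-3,9-dihydroxy bicyclic 12-formate, cis-fused, (E)-C7=C11 (overview numbering) | O[C@H]1C[C@H]2[C@H](C)[C@@H](O)C/C(=C(/C)COC=O)[C@H]2C=C1C | intermediate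
24 | target, (1R,3S,6R,9S,10S)-3,9-diacetoxy bicyclic 12-formate, cis-fused, (E)-C7=C11 (overview numbering) | CC(=O)O[C@H]1C[C@H]2[C@H](C)[C@@H](OC(C)=O)C/C(=C(/C)COC=O)[C@H]2C=C1C | target

**Totals**
Total step count: 14. Longest linear sequence: 14 steps (1 to 24); 3, 10 and 16 enter at steps 2, 7 and 9.

**Steps most likely to fail, with fallbacks**

Step 13 (proposed new method). What may go wrong: H-atom transfer that is not selective for the vinyl group, protonolysis of the alkylchromium before ring closure, or radical addition to the carbonyl followed by fragmentation of the alkoxyl radical. The fallback uses known chemistry and sets out from 19. A Wacker oxidation (PdCl2, CuCl, O2, DMF/H2O, buffered) of the terminal vinyl group should give methyl ketone F1. Reduction with Zn(BH4)2 gives secondary alcohol F2 (either C10 epimer serves). An Appel reaction (I2, PPh3, imidazole) gives secondary iodide F3. PPTS in acetone/H2O removes the acetal and the silyl ether to give iodo aldehyde F4. CrCl2 with catalytic cobalt phthalocyanine in DMF (alkylchromium formation from an alkyl iodide, aldehyde-selective intramolecular addition under the same allylic-strain control) closes ring B and returns to 23.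

Step 8 (with step 9). What may go wrong: erosion of enolate geometry during triflation, giving E/Z mixtures, or slow coupling at the tetrasubstituted carbon. The fallback sets the geometry through an s-cis diene instead and sets out from 9. CDI then MeNHOMe·HCl gives Weinreb amide F5. (1,3-Dioxolan-2-ylmethyl)magnesium bromide gives ketone F6. Kinetic enolisation towards C8 with KN(SiMe3)2 and PhNTf2 gives enol triflate F7 (its geometry is irrelevant). Suzuki–Miyaura coupling with isopropenylboronic acid pinacol ester (Pd(dppf)Cl2, K3PO4) gives diene F8. Nickel-catalysed 1,4-hydroboration (Ni(cod)2, PCy3, pinacolborane; zerovalent nickel binds only the s-cis 1,3-diene) then NaBO3·4H2O oxidation puts H on C8 and OH on C12 with C8 and C12 cis, and returns to 18.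

Step 12. What may go wrong: migration of the β,γ-double bond into conjugation with the new aldehyde, or loss of the formate under aqueous acid. The fallback carries C9 at the alcohol level and oxidises it under neutral conditions; it sets out from 15. B-alkyl Suzuki–Miyaura coupling of 15 with the pre-formed 9-BBN adduct of tert-butyldimethylsilyl vinyl ether (Pd(dppf)Cl2, K3PO4) gives silyloxyethyl enoate F9. i-Bu2AlH gives allylic alcohol F10. 2,2,2-Trifluoroethyl formate gives formate F11. HF·pyridine removes both silyl groups to give diol F12. Primary-selective oxidation with TEMPO/PhI(OAc)2 returns to 20.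

**Further compounds**
F1 | step 13 | methyl ketone from 19 (C1 acetyl in place of vinyl) | CC[Si](CC)(CC)O[C@H]1C[C@@H](C(C)=O)[C@@H](/C(CC2OCCO2)=C(\C)COC=O)C=C1C
F2 | step 13 | secondary alcohol from F1 (C10 epimers) | CC[Si](CC)(CC)O[C@H]1C[C@@H](C(C)O)[C@@H](/C(CC2OCCO2)=C(\C)COC=O)C=C1C
F3 | step 13 | secondary iodide from F2 (C10 epimers) | CC[Si](CC)(CC)O[C@H]1C[C@@H](C(C)I)[C@@H](/C(CC2OCCO2)=C(\C)COC=O)C=C1C
F4 | step 13 | iodo aldehyde with free C3 hydroxyl | O[C@H]1C[C@@H](C(C)I)[C@@H](/C(CC=O)=C(\C)COC=O)C=C1C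
F5 | step 8 | Weinreb amide of 9 | CC[Si](CC)(CC)O[C@H]1C[C@@H](C=C)[C@@H](C(=O)N(C)OC)C=C1C
F6 | step 8 | (1,3-dioxolan-2-yl)methyl ketone | CC[Si](CC)(CC)O[C@H]1C[C@@H](C=C)[C@@H](C(=O)CC2OCCO2)C=C1C
F7 | step 8 | enol triflate of F6 towards C8 | CC[Si](CC)(CC)O[C@H]1C[C@@H](C=C)[C@@H](C(OS(=O)(=O)C(F)(F)F)=CC2OCCO2)C=C1C
F8 | step 8 | 2-isopropenyl diene | CC[Si](CC)(CC)O[C@H]1C[C@@H](C=C)[C@@H](C(=CC2OCCO2)C(C)=C)C=C1C
F9 | step 12 | ethyl (E)-5-(tert-butyldimethylsilyloxy)-2-methyl-3-[ring A unit]pent-2-enoate | CC[Si](CC)(CC)O[C@H]1C[C@@H](C=C)[C@@H](/C(CCO[Si](C)(C)C(C)(C)C)=C(\C)C(=O)OCC)C=C1C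
F10 | step 12 | allylic alcohol from F9 | CC[Si](CC)(CC)O[C@H]1C[C@@H](C=C)[C@@H](/C(CCO[Si](C)(C)C(C)(C)C)=C(\C)CO)C=C1C
F11 | step 12 | formate of F10 | CC[Si](CC)(CC)O[C@H]1C[C@@H](C=C)[C@@H](/C(CCO[Si](C)(C)C(C)(C)C)=C(\C)COC=O)C=C1C
F12 | step 12 | diol formate (C3–OH and C9–OH free) | O[C@H]1C[C@@H](C=C)[C@@H](/C(CCO)=C(\C)COC=O)C=C1C
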